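**Plan**

- Enabling feature: in the ten-membered ring, C6 is a carbinol carbon allylic to C4=C5 and bonded to C7, and C7 carries the C11(=C13) unit of the methylene lactone ring. This homoallylic alcohol is what a [2,3]-Wittig shift of a C6–O–C13 diallyl ether produces.
- Retrosynthetic cuts, in order: the four epoxide C–O bonds (C1/C10, C4/C5); the O8–C12 lactone bond and the O6 angeloyl bond; C6–C7 (back to the thirteen-membered ether); the C6–O ether bond; C8–C9; C7=C11.
- Forward: geraniol gives the C1–C6/C9/C10 allylic sulfone. Dihydroxyacetone and the ylide give a butenolide that supplies C7, C8 and C11–C13 and tells C12 from C13. Sulfone acylation then joins C8–C9.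
- Rings: thirteen-membered ether (Williamson), ten-membered carbocycle (ring contraction), γ-lactone (oxidative lactonisation), then the two oxiranes.
- Stereochemistry: C8 from a CBS reduction; C6 and C7 from the Wittig shift, steered by C8 and the E-olefins; C1, C10, C4, C5 from the Shi ketone on the outer olefin faces; olefin geometry from geraniol and from the butenolide ring; the Z-ester from angelic acid.

Key step: step 17

Remark: germacrane numbering (C1 to C15) is used for all intermediates, α/β refer to the usual germacranolide drawing (H7 α), and 1,3-dihydroxyacetone is charged as its commercial dimer, which dissociates in solution.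

**Step 1**
Reactants: 1 geraniol
Product: 2 geranyl 4-methoxybenzyl ether (C6–OPMB)
Conditions: NaH, 4-methoxybenzyl chloride, n-Bu4NI (cat.), THF/DMF, 0 °C to rt
Reagents that add atoms: 4-methoxybenzyl chloride, COc1ccc(CCl)cc1
Why: Williamson etherification of the primary allylic alkoxide masks O6 with a group that should survive organolithium, SmI2, borane and silyl triflate chemistry and can later be removed oxidatively.

**Step 2**
Reactants: 2 geranyl 4-methoxybenzyl ether
Product: 3 (2E,6E)-8-(4-methoxybenzyloxy)-2,6-dimethylocta-2,6-dien-1-ol (C9 alcohol)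
Conditions: SeO2 (0.3 equiv), t-BuOOH, salicylic acid (cat.), CH2Cl2, rt
Reagents that add atoms: tert-butyl hydroperoxide, CC(C)(C)OO (terminal oxidant); selenium dioxide, O=[Se]=O (catalytic oxygen carrier)
Why: Catalytic SeO2 allylic oxidation (ene reaction, then [2,3]-shift) should hydroxylate the E-methyl of the terminal trisubstituted olefin selectively, which fixes the E geometry of C10=C1, while the C4=C5 olefin is deactivated by its allylic ether.

**Step 3**
Reactants: 3 C9 alcohol
Product: 4 (2E,6E)-1-bromo-8-(4-methoxybenzyloxy)-2,6-dimethylocta-2,6-diene (C9 bromide)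
Conditions: CBr4, PPh3, CH2Cl2, 0 °C
Reagents that add atoms: carbon tetrabromide, BrC(Br)(Br)Br
Why: Appel bromination displaces the phosphonium-activated primary allylic oxygen by SN2 and should not transpose the olefin at 0 °C.

**Step 4**
Reactants: 4 C9 bromide
Product: 5 (2E,6E)-8-(4-methoxybenzyloxy)-2,6-dimethylocta-2,6-dien-1-yl phenyl sulfone (C9 sulfone)
Conditions: PhSO2Na, DMF, rt
Reagents that add atoms: sodium benzenesulfinate, [Na+].[O-]S(=O)c1ccccc1
Why: S-alkylation of the sulfinate by the primary allylic bromide (SN2) gives the allylic sulfone whose α-carbon C9 can be lithiated.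

**Step 5**
Reactants: 6 1,3-dihydroxyacetone; 7 ethyl (triphenylphosphoranylidene)acetate
Product: 9 4-(hydroxymethyl)furan-2(5H)-one, via ethyl 4-hydroxy-3-(hydroxymethyl)but-2-enoate 8 (not isolated)
Conditions: CH2Cl2, rt
Reagents that add atoms: none
Why: Wittig olefination of the ketone gives the symmetrical diol ester 8, in which one hydroxymethyl arm is necessarily cis to the ester and lactonises, so the butenolide ring distinguishes the future C12 (ring CH2O) from C13 (exocyclic CH2OH).

**Step 6**
Reactants: 9 4-(hydroxymethyl)furan-2(5H)-one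
Product: 10 4-[(tert-butyldimethylsilyloxy)methyl]furan-2(5H)-one
Conditions: TBSCl, imidazole, CH2Cl2, 0 °C to rt
Reagents that add atoms: tert-butyldimethylsilyl chloride, CC(C)(C)[Si](C)(C)Cl
Why: Imidazole-promoted silylation of the primary alcohol puts a TBS group on O13 that can later be removed in the presence of TIPS ethers.

**Step 7**
Reactants: 10 silylated butenolide
Product: 11 4-hydroxy-N-methoxy-N-methyl-3-[(tert-butyldimethylsilyloxy)methyl]but-2-enamide (free CH2OH, C12, cis to the amide carbonyl C8; CH2OTBS, C13, trans)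
Conditions: MeNH(OMe)·HCl, AlMe3, CH2Cl2, 0 °C to rt; cold aqueous Rochelle salt work-up, used at once
Reagents that add atoms: N,O-dimethylhydroxylamine hydrochloride, CNOC.Cl
Why: Weinreb aminolysis by the aluminium amide opens the lactone at the acyl C–O bond, which keeps the C8 carbonyl cis to the freed C12 hydroxymethyl, and conjugate addition is blocked by the fully substituted β-carbon.

**Step 8**
Reactants: 11 hydroxy Weinreb amide
Product: 12 N-methoxy-N-methyl-3-[(tert-butyldimethylsilyloxy)methyl]-4-(triisopropylsilyloxy)but-2-enamide (CH2OTIPS, C12, cis to the amide carbonyl)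
Conditions: TIPSOTf, 2,6-lutidine, CH2Cl2, −78 to 0 °C
Reagents that add atoms: triisopropylsilyl trifluoromethanesulfonate, CC(C)[Si](OS(=O)(=O)C(F)(F)F)(C(C)C)C(C)C
Why: Fast silyl triflate silylation at low temperature caps O12 before the cis hydroxy amide can relactonise.

**Step 9**
Reactants: 5 C9 sulfone; 12 Weinreb amide
Product: 13 6-(4-methoxybenzyloxy)-9-(phenylsulfonyl)-13-(tert-butyldimethylsilyloxy)-12-(triisopropylsilyloxy)-6,7-secogermacra-1(10)E,4E,7(11)-trien-8-one (C9 epimers; C12 arm cis to C8)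
Conditions: 5, n-BuLi, THF, −78 °C; then 12, −78 to −30 °C; aq. NH4Cl
Reagents that add atoms: none
Why: The α-lithio allylic sulfone reacts at its α-carbon with the Weinreb amide (sulfone acylation), whose chelated tetrahedral intermediate prevents over-addition, and this forms the C8–C9 bond.

**Step 10**
Reactants: 13 β-keto sulfone
Product: 14 6-(4-methoxybenzyloxy)-13-(tert-butyldimethylsilyloxy)-12-(triisopropylsilyloxy)-6,7-secogermacra-1(10)E,4E,7(11)-trien-8-one
Conditions: SmI2, THF/MeOH, −78 °C
Reagents that add atoms: none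
Why: SmI2 reductive desulfonylation of a β-keto sulfone (ketyl formation, loss of sulfinate, α-protonation of the samarium enolate by MeOH) should be faster than enone reduction and leaves C10=C1 out of conjugation.

**Step 11**
Reactants: 14 enone
Product: 15 (8S)-6-(4-methoxybenzyloxy)-13-(tert-butyldimethylsilyloxy)-12-(triisopropylsilyloxy)-6,7-secogermacra-1(10)E,4E,7(11)-trien-8-ol
Conditions: (R)-2-methyl-CBS-oxazaborolidine [(R)-1-methyl-3,3-diphenyltetrahydro-1H,3H-pyrrolo[1,2-c][1,3,2]oxazaborole, C18H20BNO] (0.5 equiv), catecholborane, toluene, −78 °C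
Reagents that add atoms: none
Why: Corey–Bakshi–Shibata reduction with the (R)-oxazaborolidine treats the E-alkenyl group as the large substituent and should deliver hydride to the face that gives the 8S carbinol, while catecholborane at −78 °C leaves the olefins alone.

**Step 12**
Reactants: 15 (8S)-allylic alcohol
Product: 16 (8S)-6-(4-methoxybenzyloxy)-13-(tert-butyldimethylsilyloxy)-8,12-bis(triisopropylsilyloxy)-6,7-secogermacra-1(10)E,4E,7(11)-triene
Conditions: TIPSOTf, 2,6-lutidine, CH2Cl2, −78 to 0 °C
Reagents that add atoms: triisopropylsilyl trifluoromethanesulfonate, CC(C)[Si](OS(=O)(=O)C(F)(F)F)(C(C)C)C(C)C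
Why: Silyl triflate silylation protects the hindered secondary allylic alcohol as a TIPS ether that tolerates NaH and s-BuLi and migrates only slowly.

**Step 13**
Reactants: 16 tris-silyl ether
Product: 17 (8S)-6-(4-methoxybenzyloxy)-8,12-bis(triisopropylsilyloxy)-6,7-secogermacra-1(10)E,4E,7(11)-trien-13-ol
Conditions: pyridinium p-toluenesulfonate (0.2 equiv), MeOH, rt
Reagents that add atoms: none
Why: Acid-catalysed methanolysis cleaves the primary TBS ether far faster than the primary and secondary TIPS ethers, so only O13 should be freed.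

**Step 14**
Reactants: 17 C13 alcohol
Product: 18 (8S)-13-chloro-6-(4-methoxybenzyloxy)-8,12-bis(triisopropylsilyloxy)-6,7-secogermacra-1(10)E,4E,7(11)-triene
Conditions: MsCl, 2,4,6-collidine, LiCl, DMF, 0 °C
Reagents that add atoms: lithium chloride, [Li+].[Cl-]
Why: In situ mesylation followed by chloride exchange converts the primary allylic alcohol into the chloride by SN2 under non-acidic conditions, without transposition.

**Step 15**
Reactants: 18 C13 chloride
Product: 19 (8S)-13-chloro-8,12-bis(triisopropylsilyloxy)-6,7-secogermacra-1(10)E,4E,7(11)-trien-6-ol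
Conditions: DDQ, CH2Cl2/pH 7 phosphate buffer, 0 °C
Reagents that add atoms: none
Why: DDQ cleaves the 4-methoxybenzyl ether oxidatively through its benzylic cation and hemiacetal, and the buffered conditions should leave the allylic chloride and the silyl ethers intact.

**Step 16**
Reactants: 19 chloro alcohol
Product: 20 (8S)-8,12-bis(triisopropylsilyloxy)-6,13-epoxy-6,7-secogermacra-1(10)E,4E,7(11)-triene (thirteen-membered diallyl ether; ring bonds trans across all three olefins)
Conditions: NaH, n-Bu4NI (cat.), THF, 50 °C, slow addition to 0.002 M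
Reagents that add atoms: none
Why: Intramolecular Williamson etherification under high dilution (SN2 of the C6 alkoxide on the C13 allylic chloride) should close the thirteen-membered ether, because three E-olefins keep transannular strain low and the alkoxide is far from both silyl ethers.

**Step 17**
Reactants: 20 thirteen-membered diallyl ether
Product: 22 6α-hydroxy-8α,12-bis(triisopropylsilyloxy)germacra-1(10)E,4E,11(13)-triene (7αH), via C6-lithiated ether 21 (not isolated)
Conditions: s-BuLi, THF, −78 °C; AcOH/THF quench at −78 °C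
Reagents that add atoms: none
Why: s-BuLi removes a C6 proton to give the α-oxy allyllithium 21, which undergoes a concerted suprafacial [2,3]-sigmatropic shift through a five-membered envelope transition state in which C6 bonds to C7 while O–C13 breaks and C11=C13 appears. The closest known reaction type is the [2,3]-Wittig ring contraction of thirteen-membered diallylic and propargylic allylic ethers to ten-membered carbocyclic homoallylic alcohols. The ten-membered carbocycle closes by ring contraction, an intramolecular SN2′-type attack of the C6 carbanion on C7 that expels O, C13 and C11 from the ring. The anti C6/C7 relationship (6α-O, 7α-H) follows from the trans ring geometry of the C13–C11=C7–C8 allyl unit with the C5 vinyl group exo on the envelope, and the absolute sense follows from C8, since C6 should reach the C7 face anti to the C8–OTIPS bond while the C9 ring bond lies near the olefin plane to avoid A(1,3) strain with the cis CH2OTIPS arm. The step needs lithiation at C6 and not at C13 or C12, which is favoured because C6 is the only ether methylene next to an unsubstituted vinylic CH, whereas C13 and C12 sit on the fully substituted C11 between two TIPS groups. The cold quench keeps the new lithium alkoxide from taking the C8 silyl group or drifting to [1,2]-shift products.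

**Step 18**
Reactants: 22 C6 alcohol; 23 angelic acid [(Z)-2-methylbut-2-enoic acid]
Product: 25 6α-angeloyloxy-8α,12-bis(triisopropylsilyloxy)germacra-1(10)E,4E,11(13)-triene, via angelic 2,4,6-trichlorobenzoic anhydride 24 (not isolated)
Conditions: 23, 2,4,6-trichlorobenzoyl chloride, Et3N, toluene, rt; then 22, 65 °C
Reagents that add atoms: none
Why: Yamaguchi-type acylation with the preformed mixed anhydride 24 and no nucleophilic catalyst should esterify the hindered C6 alcohol while avoiding base-induced Z to E isomerisation of the angeloyl group.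

**Step 19**
Reactants: 25 angelate bis-silyl ether
Product: 26 6α-angeloyloxygermacra-1(10)E,4E,11(13)-triene-8α,12-diol
Conditions: TBAF, AcOH (1:1), THF, rt
Reagents that add atoms: none
Why: Fluoride cleaves both TIPS ethers, and buffering with AcOH should suppress O6 to O8 acyl migration without exposing the acid-sensitive 1,5-diene to strong acid.

**Step 20**
Reactants: 26 diol
Product: 29 6α-angeloyloxygermacra-1(10)E,4E,11(13)-trien-12,8α-olide, via hydroxy enal 27 (not isolated), via lactol 28 (not isolated)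
Conditions: TEMPO (2,2,6,6-tetramethylpiperidin-1-oxyl, C9H18NO; 0.2 equiv), PhI(OAc)2, CH2Cl2, rt
Reagents that add atoms: none
Why: TEMPO/PhI(OAc)2 oxidation takes the primary allylic alcohol to enal 27, which the C8 hydroxyl traps as lactol 28 before further oxidation to the γ-lactone (oxidative lactonisation of a 1,4-diol), and with O6 blocked by the angelate only the trans-fused 8,12-olide can form.

**Step 21**
Reactants: 29 diene lactone
Product: 30 1β,10α:4α,5β-diepoxy-6α-angeloyloxygermacr-11(13)-en-12,8α-olide (1R,4R,5R,6S,7R,8S,10R), the target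
Conditions: D-fructose-derived Shi ketone (1,2:4,5-di-O-isopropylidene-β-D-erythro-2,3-hexodiulo-2,6-pyranose, C12H18O6; 0.6 equiv), Oxone (2KHSO5·KHSO4·K2SO4), K2CO3, n-Bu4NHSO4, MeCN/CH2(OMe)2/aq. Na2B4O7–Na2EDTA buffer, 0 °C
Reagents that add atoms: potassium peroxymonosulfate (active salt of Oxone), [K+].[O-]S(=O)(=O)OO
Why: Shi asymmetric epoxidation oxidises the two electron-rich E-trisubstituted ring olefins through a spiro transition state to the (R,R)-epoxides, that is 1β,10α and 4α,5β, which is also the outer face of the crown conformer, while the conjugated methylene lactone and the angelate are too electron-poor for the dioxirane.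

**Compound list**

1 | geraniol | CC(C)=CCC/C(C)=C/CO | starting material
2 | geranyl 4-methoxybenzyl ether | CC(C)=CCC/C(C)=C/COCc1ccc(OC)cc1 | intermediate
3 | (2E,6E)-8-(4-methoxybenzyloxy)-2,6-dimethylocta-2,6-dien-1-ol | OC/C(C)=C/CC/C(C)=C/COCc1ccc(OC)cc1 | intermediate
4 | (2E,6E)-1-bromo-8-(4-methoxybenzyloxy)-2,6-dimethylocta-2,6-diene | BrC/C(C)=C/CC/C(C)=C/COCc1ccc(OC)cc1 | intermediate
5 | (2E,6E)-8-(4-methoxybenzyloxy)-2,6-dimethylocta-2,6-dien-1-yl phenyl sulfone | O=S(=O)(C/C(C)=C/CC/C(C)=C/COCc1ccc(OC)cc1)c1ccccc1 | intermediate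
6 | 1,3-dihydroxyacetone | OCC(=O)CO | starting material
7 | ethyl (triphenylphosphoranylidene)acetate | CCOC(=O)C=P(c1ccccc1)(c1ccccc1)c1ccccc1 | starting material
8 | ethyl 4-hydroxy-3-(hydroxymethyl)but-2-enoate | CCOC(=O)C=C(CO)CO | intermediate (not isolated)
9 | 4-(hydroxymethyl)furan-2(5H)-one | O=C1C=C(CO)CO1 | intermediate
10 | 4-[(tert-butyldimethylsilyloxy)methyl]furan-2(5H)-one | O=C1C=C(CO[Si](C)(C)C(C)(C)C)CO1 | intermediate
11 | 4-hydroxy-N-methoxy-N-methyl-3-[(tert-butyldimethylsilyloxy)methyl]but-2-enamide (CH2OH cis to C=O) | CON(C)C(=O)/C=C(\CO)CO[Si](C)(C)C(C)(C)C | intermediate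
12 | N-methoxy-N-methyl-3-[(tert-butyldimethylsilyloxy)methyl]-4-(triisopropylsilyloxy)but-2-enamide (CH2OTIPS cis to C=O) | CON(C)C(=O)/C=C(\CO[Si](C(C)C)(C(C)C)C(C)C)CO[Si](C)(C)C(C)(C)C | intermediate
13 | 6-(4-methoxybenzyloxy)-9-(phenylsulfonyl)-13-(tert-butyldimethylsilyloxy)-12-(triisopropylsilyloxy)-6,7-secogermacra-1(10)E,4E,7(11)-trien-8-one (C9 epimers) | COc1ccc(COC/C=C(\C)CC/C=C(\C)C(C(=O)/C=C(\CO[Si](C(C)C)(C(C)C)C(C)C)CO[Si](C)(C)C(C)(C)C)S(=O)(=O)c2ccccc2)cc1 | intermediate
14 | 6-(4-methoxybenzyloxy)-13-(tert-butyldimethylsilyloxy)-12-(triisopropylsilyloxy)-6,7-secogermacra-1(10)E,4E,7(11)-trien-8-one | COc1ccc(COC/C=C(\C)CC/C=C(\C)CC(=O)/C=C(\CO[Si](C(C)C)(C(C)C)C(C)C)CO[Si](C)(C)C(C)(C)C)cc1 | intermediate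
15 | (8S)-6-(4-methoxybenzyloxy)-13-(tert-butyldimethylsilyloxy)-12-(triisopropylsilyloxy)-6,7-secogermacra-1(10)E,4E,7(11)-trien-8-ol | COc1ccc(COC/C=C(\C)CC/C=C(\C)C[C@H](O)/C=C(\CO[Si](C(C)C)(C(C)C)C(C)C)CO[Si](C)(C)C(C)(C)C)cc1 | intermediate
16 | (8S)-6-(4-methoxybenzyloxy)-13-(tert-butyldimethylsilyloxy)-8,12-bis(triisopropylsilyloxy)-6,7-secogermacra-1(10)E,4E,7(11)-triene | COc1ccc(COC/C=C(\C)CC/C=C(\C)C[C@H](O[Si](C(C)C)(C(C)C)C(C)C)/C=C(\CO[Si](C(C)C)(C(C)C)C(C)C)CO[Si](C)(C)C(C)(C)C)cc1 | intermediate
17 | (8S)-6-(4-methoxybenzyloxy)-8,12-bis(triisopropylsilyloxy)-6,7-secogermacra-1(10)E,4E,7(11)-trien-13-ol | COc1ccc(COC/C=C(\C)CC/C=C(\C)C[C@H](O[Si](C(C)C)(C(C)C)C(C)C)/C=C(\CO[Si](C(C)C)(C(C)C)C(C)C)CO)cc1 | intermediate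
18 | (8S)-13-chloro-6-(4-methoxybenzyloxy)-8,12-bis(triisopropylsilyloxy)-6,7-secogermacra-1(10)E,4E,7(11)-triene | COc1ccc(COC/C=C(\C)CC/C=C(\C)C[C@H](O[Si](C(C)C)(C(C)C)C(C)C)/C=C(\CO[Si](C(C)C)(C(C)C)C(C)C)CCl)cc1 | intermediate
19 | (8S)-13-chloro-8,12-bis(triisopropylsilyloxy)-6,7-secogermacra-1(10)E,4E,7(11)-trien-6-ol | OC/C=C(\C)CC/C=C(\C)C[C@H](O[Si](C(C)C)(C(C)C)C(C)C)/C=C(\CO[Si](C(C)C)(C(C)C)C(C)C)CCl | intermediate
20 | (8S)-8,12-bis(triisopropylsilyloxy)-6,13-epoxy-6,7-secogermacra-1(10)E,4E,7(11)-triene (thirteen-membered diallyl ether) | O1C/C(CO[Si](C(C)C)(C(C)C)C(C)C)=C/[C@@H](O[Si](C(C)C)(C(C)C)C(C)C)C/C(C)=C/CC/C(C)=C/C1 | intermediate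
21 | C6-lithiated ether (6-lithio derivative of 20) | O1C/C(CO[Si](C(C)C)(C(C)C)C(C)C)=C/[C@@H](O[Si](C(C)C)(C(C)C)C(C)C)C/C(C)=C/CC/C(C)=C/C1[Li] | intermediate (not isolated)
22 | 6α-hydroxy-8α,12-bis(triisopropylsilyloxy)germacra-1(10)E,4E,11(13)-triene | C=C(CO[Si](C(C)C)(C(C)C)C(C)C)[C@@H]1[C@@H](O[Si](C(C)C)(C(C)C)C(C)C)C/C(C)=C/CC/C(C)=C/[C@H]1O | intermediate
23 | angelic acid, (Z)-2-methylbut-2-enoic acid | C/C=C(/C)C(=O)O | starting material
24 | angelic 2,4,6-trichlorobenzoic anhydride | C/C=C(/C)C(=O)OC(=O)c1c(Cl)cc(Cl)cc1Cl | intermediate (not isolated)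
25 | 6α-angeloyloxy-8α,12-bis(triisopropylsilyloxy)germacra-1(10)E,4E,11(13)-triene | C=C(CO[Si](C(C)C)(C(C)C)C(C)C)[C@@H]1[C@@H](O[Si](C(C)C)(C(C)C)C(C)C)C/C(C)=C/CC/C(C)=C/[C@H]1OC(=O)/C(C)=C\C | intermediate
26 | 6α-angeloyloxygermacra-1(10)E,4E,11(13)-triene-8α,12-diol | C=C(CO)[C@@H]1[C@@H](O)C/C(C)=C/CC/C(C)=C/[C@H]1OC(=O)/C(C)=C\C | intermediate
27 | 6α-angeloyloxy-8α-hydroxygermacra-1(10)E,4E,11(13)-trien-12-al (hydroxy enal) | C=C(C=O)[C@@H]1[C@@H](O)C/C(C)=C/CC/C(C)=C/[C@H]1OC(=O)/C(C)=C\C | intermediate (not isolated)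
28 | 6α-angeloyloxy-8α,12-epoxygermacra-1(10)E,4E,11(13)-trien-12-ol (lactol, C12 epimers) | C=C1C(O)O[C@H]2C/C(C)=C/CC/C(C)=C/[C@@H](OC(=O)/C(C)=C\C)[C@H]12 | intermediate (not isolated)
29 | 6α-angeloyloxygermacra-1(10)E,4E,11(13)-trien-12,8α-olide | C=C1C(=O)O[C@H]2C/C(C)=C/CC/C(C)=C/[C@@H](OC(=O)/C(C)=C\C)[C@H]12 | intermediate
30 | 1β,10α:4α,5β-diepoxy-6α-angeloyloxygermacr-11(13)-en-12,8α-olide (CNP0145353.1) | C=C1C(=O)O[C@H]2C[C@@]3(C)O[C@@H]3CC[C@@]3(C)O[C@@H]3[C@@H](OC(=O)/C(C)=C\C)[C@H]12 | target

**Step count and risks**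

Total step count: 21. Longest linear sequence: 17 steps (geraniol through steps 1–4 and 9–21; the dihydroxyacetone branch through steps 5–8 and 9–21 is equally long).

Steps most likely to fail:

1. Step 17. Lithiation may stray to the C13 or C12 allylic positions, the carbanion may take a [1,2]-shift, or the C7 face may be chosen poorly. The fallback forms the same C6–C7 bond without a carbanion at C6. It sets out from 19, whose C6 alcohol is oxidised with MnO2 in CH2Cl2 to the enal (8S)-13-chloro-8,12-bis(triisopropylsilyloxy)-6,7-secogermacra-1(10)E,4E,7(11)-trien-6-al F1. Treating this with CrCl2 and NaI in THF/DMF at high dilution would effect an intramolecular Nozaki–Hiyama allylation. The allylchromium formed at C13 adds through C7 to the C6 aldehyde in a chair transition state (anti), creating the C11=C13 methylene and the ten-membered ring directly. The route is rejoined at 22.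

2. Step 21. The mobile ten-membered ring may give poor face or site selectivity, and the basic peroxide medium may degrade the methylene lactone by conjugate addition or hydrolysis. The fallback moves the oxidation ahead of lactone formation. It sets out from 25, which is diepoxidised with the same ketone and Oxone to 1β,10α:4α,5β-diepoxy-6α-angeloyloxy-8α,12-bis(triisopropylsilyloxy)germacr-11(13)-ene F2. TBAF/AcOH then gives 1β,10α:4α,5β-diepoxy-6α-angeloyloxygermacr-11(13)-ene-8α,12-diol F3. TEMPO/PhI(OAc)2 with solid NaHCO3 lactonises this, and the route is rejoined at 30.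

3. Step 18. Acylation of the hindered C6 alcohol may be slow, letting Z to E isomerisation to the tiglate or a thermal Cope rearrangement of the 1,5-diene compete at 65 °C. The fallback builds the Z-olefin on the ester at low temperature. It sets out from 22, which is esterified at rt (DCC, 4-dimethylaminopyridine, CH2Cl2) with 2-[bis(2,2,2-trifluoroethoxy)phosphoryl]propanoic acid to 6α-{2-[bis(2,2,2-trifluoroethoxy)phosphoryl]propanoyloxy}-8α,12-bis(triisopropylsilyloxy)germacra-1(10)E,4E,11(13)-triene F4. Still–Gennari olefination of this with acetaldehyde (KN(SiMe3)2, 18-crown-6, THF, −78 °C) should give the (Z)-2-methylbut-2-enoate, and the route is rejoined at 25.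

**Further compounds**

F1 | step 17 | (8S)-13-chloro-8,12-bis(triisopropylsilyloxy)-6,7-secogermacra-1(10)E,4E,7(11)-trien-6-al | O=C/C=C(\C)CC/C=C(\C)C[C@H](O[Si](C(C)C)(C(C)C)C(C)C)/C=C(\CO[Si](C(C)C)(C(C)C)C(C)C)CCl
F2 | step 21 | 1β,10α:4α,5β-diepoxy-6α-angeloyloxy-8α,12-bis(triisopropylsilyloxy)germacr-11(13)-ene | C=C(CO[Si](C(C)C)(C(C)C)C(C)C)[C@@H]1[C@@H](O[Si](C(C)C)(C(C)C)C(C)C)C[C@@]2(C)O[C@@H]2CC[C@@]2(C)O[C@@H]2[C@H]1OC(=O)/C(C)=C\C
F3 | step 21 | 1β,10α:4α,5β-diepoxy-6α-angeloyloxygermacr-11(13)-ene-8α,12-diol | C=C(CO)[C@@H]1[C@@H](O)C[C@@]2(C)O[C@@H]2CC[C@@]2(C)O[C@@H]2[C@H]1OC(=O)/C(C)=C\C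
F4 | step 18 | 6α-{2-[bis(2,2,2-trifluoroethoxy)phosphoryl]propanoyloxy}-8α,12-bis(triisopropylsilyloxy)germacra-1(10)E,4E,11(13)-triene | C=C(CO[Si](C(C)C)(C(C)C)C(C)C)[C@@H]1[C@@H](O[Si](C(C)C)(C(C)C)C(C)C)C/C(C)=C/CC/C(C)=C/[C@H]1OC(=O)C(C)P(=O)(OCC(F)(F)F)OCC(F)(F)F
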